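**Plan**
- Retrosynthesis: first the 14 O-benzyl bonds and the lower gallate ester are removed. Then the upper pyran ring is cut at O1–C2 and C3–C4 into an o-quinone methide (upper A ring plus C4 carrying C8 of the lower flavan) and a (Z)-styryl gallate (C2, C3, B ring, upper galloyl). Last, the C4–C8' bond (aryllithium + salicylaldehyde) and the enol-ester C–O bond (alkyne + acid) are cut.
- Forward: the lower unit is made from (−)-epicatechin (benzylation, silylation, C8 bromination) and joined by lithiation to the A-ring aldehyde. The resulting o-hydroxy diaryl carbinol is dehydrated to the quinone methide, and an oxa-[4+2] with the enol ester builds the upper C ring. Galloylation and hydrogenolysis finish the route.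
- Enabling feature: O1 sits ortho to the doubly benzylic C4 on a 5,7-dioxygenated (phloroglucinol) A ring, which gives a stabilised 1-oxadiene O1=C8a–C4a=C4. The C2=C3 alkene is polarised by the 4'-oxygenated B ring.
- Stereochemistry: C2'/C3' come from (−)-epicatechin. The 2,3-cis relation comes from the (Z)-enol ester, the 3,4-trans relation from the transition-state geometry, and the absolute sense at C2/C3/C4 from a chiral phosphoric acid.

Key step: step 10

Assumption: the enantiomer of the phosphoric acid that opens the quinone-methide face leading to the (2R,3R,4R) upper unit is the one used.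

**Step 1**
Reactants: 1 (−)-epicatechin
Product: 2 5,7,3',4'-tetra-O-benzyl-(−)-epicatechin
Conditions: BnBr (4.4 equiv), K2CO3, DMF, 0 °C → rt
Reagents that add atoms: benzyl bromide, BrCc1ccccc1
Why: Williamson etherification of the four phenols under carbonate base should leave the non-acidic secondary 3-OH free and does not touch C2 or C3.

**Step 2**
Reactants: 2 5,7,3',4'-tetra-O-benzyl-(−)-epicatechin
Product: 3 3-O-(tert-butyldimethylsilyl)-5,7,3',4'-tetra-O-benzylepicatechin
Conditions: TBSCl, imidazole, DMF, rt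
Reagents that add atoms: tert-butyldimethylsilyl chloride, C[Si](C)(Cl)C(C)(C)C
Why: Standard silylation of the only free hydroxyl removes the acidic proton ahead of the halogen–lithium exchange.

**Step 3**
Reactants: 3 3-O-TBS-5,7,3',4'-tetra-O-benzylepicatechin
Product: 4 8-bromo-3-O-TBS-5,7,3',4'-tetra-O-benzylepicatechin
Conditions: NBS (1.0 equiv), CH2Cl2, −78 °C → rt
Reagents that add atoms: N-bromosuccinimide, O=C1CCC(=O)N1Br
Why: Electrophilic aromatic bromination of the trioxygenated A ring should occur at C8, the established site for benzylated flavan-3-ols (C6 is flanked by two benzyloxy groups).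

**Step 4**
Reactants: 5 2,4,6-trihydroxybenzaldehyde
Product: 6 2,4-bis(benzyloxy)-6-hydroxybenzaldehyde
Conditions: BnBr (2.0 equiv), K2CO3, DMF, 0 °C → rt
Reagents that add atoms: benzyl bromide, BrCc1ccccc1
Why: Williamson etherification stops at the dibenzyl ether because the last ortho hydroxyl is chelated to the formyl group and is the least nucleophilic.

**Step 5**
Reactants: 6 2,4-bis(benzyloxy)-6-hydroxybenzaldehyde
Product: 7 2,4-bis(benzyloxy)-6-(tert-butyldimethylsilyloxy)benzaldehyde
Conditions: TBSCl, imidazole, DMAP (cat.), CH2Cl2, rt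
Reagents that add atoms: tert-butyldimethylsilyl chloride, C[Si](C)(Cl)C(C)(C)C
Why: Silylation of the phenol prevents proton quench of the aryllithium and keeps the aldehyde electrophilic (a phenoxide would deactivate it).

**Step 6**
Reactants: 4 8-bromo-3-O-TBS-5,7,3',4'-tetra-O-benzylepicatechin; 7 2,4-bis(benzyloxy)-6-(tert-butyldimethylsilyloxy)benzaldehyde
Product: 9 bis-silylated diaryl carbinol (lower flavan C8–CH(OH)–upper A ring; both carbinol epimers), via 8-lithioflavan 8 (not isolated)
Conditions: n-BuLi (1.05 equiv), THF, −78 °C; then 7, −78 → −20 °C; aq NH4Cl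
Reagents that add atoms: none
Why: Bromine–lithium exchange followed by 1,2-addition of the aryllithium to the aldehyde forms the C4–C8' bond; the carbinol configuration is irrelevant because this carbon becomes sp2 in step 10, and any O→O silyl shift is irrelevant because step 7 removes both silyl groups.

**Step 7**
Reactants: 9 bis-silylated diaryl carbinol
Product: 10 desilylated o-hydroxy diaryl carbinol (phenol, carbinol OH and lower 3-OH free)
Conditions: TBAF (2.5 equiv), THF, 0 °C → rt; aq NH4Cl, chromatography on Et3N-deactivated silica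
Reagents that add atoms: none
Why: Fluoride-induced desilylation of the aryl and the secondary alkyl silyl ether under non-acidic conditions should leave the easily ionised bis(trioxyaryl)carbinol intact.

**Step 8**
Reactants: 11 3,4-bis(benzyloxy)benzaldehyde
Product: 12 4-ethynyl-1,2-bis(benzyloxy)benzene
Conditions: dimethyl (1-diazo-2-oxopropyl)phosphonate, K2CO3, MeOH/THF, rt
Reagents that add atoms: dimethyl (1-diazo-2-oxopropyl)phosphonate, CC(=O)C(=[N+]=[N-])P(=O)(OC)OC
Why: Seyferth–Gilbert homologation with the Ohira–Bestmann reagent converts the aryl aldehyde into the terminal alkyne under mild base.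

**Step 9**
Reactants: 12 4-ethynyl-1,2-bis(benzyloxy)benzene; 13 3,4,5-tris(benzyloxy)benzoic acid
Product: 14 (Z)-2-[3,4-bis(benzyloxy)phenyl]ethenyl 3,4,5-tris(benzyloxy)benzoate
Conditions: [Ru(methallyl)2(dppb)] (2 mol%), toluene, 60 °C
Reagents that add atoms: none
Why: Ruthenium-catalysed anti-Markovnikov hydro-oxycarbonylation of a terminal alkyne proceeds through a Ru-vinylidene and should deliver the (Z)-enol ester, the geometry that becomes the 2,3-cis relation.

**Step 10**
Reactants: 10 desilylated o-hydroxy diaryl carbinol; 14 (Z)-2-[3,4-bis(benzyloxy)phenyl]ethenyl 3,4,5-tris(benzyloxy)benzoate (1.5 equiv)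
Product: 16 5,7,3',4'-tetra-O-benzylepicatechin-3-O-(tri-O-benzylgallate)-(4β→8)-5,7,3',4'-tetra-O-benzylepicatechin (lower 3-OH free), via o-quinone methide 15 (not isolated)
Conditions: TRIP [3,3'-bis(2,4,6-triisopropylphenyl)-1,1'-binaphthyl-2,2'-diyl hydrogen phosphate] (10 mol%, its enantiomer chosen to give 16), 5 Å MS, toluene, −40 → 0 °C
Reagents that add atoms: none
Why: Proposed new method: the acid dehydrates 10 to the push–pull o-quinone methide 15 (1-oxadiene O1=C8a–C4a=C4, held as a hydrogen-bonded ion pair with the chiral phosphate), whose electrophilic C4 is attacked by the acyloxy-bearing carbon of 14 while the developing 4-benzyloxybenzyl cation at C2 is captured by O1, an asynchronous inverse-electron-demand oxa-[4+2] (hetero-Diels–Alder) cycloaddition whose closest known reaction type is the chiral Brønsted-acid-catalysed [4+2] of o-quinone methides from o-hydroxybenzhydrols with styrenes or enol ethers, here extended to a 1,2-disubstituted (Z)-β-acyloxystyrene and a quinone methide with a peri alkoxy group. The upper pyran ring closes by this intermolecular [4+2] through a six-membered transition state, C3–C4 bond formation leading and O1–C2 collapse of the ion pair following before C2–C3 rotation can occur. The regiochemistry required (C3 to C4, O1 to C2) is secured by the para-benzyloxy group of the styrene, which stabilises positive charge at C2 far better than the acyloxy group could at C3. The 2,3-cis relation follows from suprafacial addition to the (Z)-alkene, and the 3,4-trans relation should follow because the 5-benzyloxy group turns the C4 aryl (lower unit) syn to the quinone-methide oxygen, from where it swings quasi-axial as the ring forms, while the endo approach usual for styrenes places the 3-acyloxy and 2-aryl groups trans to it. The absolute configuration (2R,3R,4R) is set by the face of 15 left open by the bound phosphate, and because the lower unit is already chiral a wrong-face adduct is a diastereomer removable by chromatography. The step also needs chemoselectivity for the alkene over the free lower 3-OH and water, which is expected because their additions to 15 are reversible whereas the cycloaddition is not.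

**Step 11**
Reactants: 16 protected dimer with free lower 3-OH; 13 3,4,5-tris(benzyloxy)benzoic acid
Product: 17 tetradeca-O-benzyl-3,3'-di-O-galloylprocyanidin B2
Conditions: 13 (3 equiv), DCC, DMAP, CH2Cl2, rt
Reagents that add atoms: none
Why: Steglich esterification acylates the single remaining hydroxyl (the hindered axial lower 3-OH, hence excess reagents) without touching any stereocentre.

**Step 12**
Reactants: 17 tetradeca-O-benzyl-3,3'-di-O-galloylprocyanidin B2
Product: 18 3,3'-di-O-galloylprocyanidin B2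
Conditions: H2 (1 atm), 20% Pd(OH)2/C, THF/MeOH/H2O, rt
Reagents that add atoms: none
Why: Hydrogenolysis over Pearlman's catalyst should remove all fourteen benzyl ethers under neutral conditions that spare the gallate esters, the acid-labile C4–C8 bond and all stereocentres.

**Compound list**
1 | (−)-epicatechin | c1c(O)cc(O)c2c1O[C@H](c1ccc(O)c(O)c1)[C@H](O)C2 | starting material
2 | 5,7,3',4'-tetra-O-benzyl-(−)-epicatechin | c1c(OCc4ccccc4)cc(OCc4ccccc4)c2c1O[C@H](c1ccc(OCc4ccccc4)c(OCc4ccccc4)c1)[C@H](O)C2 | intermediate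
3 | 3-O-TBS-5,7,3',4'-tetra-O-benzylepicatechin | c1c(OCc4ccccc4)cc(OCc4ccccc4)c2c1O[C@H](c1ccc(OCc4ccccc4)c(OCc4ccccc4)c1)[C@H](O[Si](C)(C)C(C)(C)C)C2 | intermediate
4 | 8-bromo-3-O-TBS-5,7,3',4'-tetra-O-benzylepicatechin | Brc1c(OCc4ccccc4)cc(OCc4ccccc4)c2c1O[C@H](c1ccc(OCc4ccccc4)c(OCc4ccccc4)c1)[C@H](O[Si](C)(C)C(C)(C)C)C2 | intermediate
5 | 2,4,6-trihydroxybenzaldehyde | O=Cc1c(O)cc(O)cc1O | starting material
6 | 2,4-bis(benzyloxy)-6-hydroxybenzaldehyde | O=Cc1c(O)cc(OCc2ccccc2)cc1OCc1ccccc1 | intermediate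
7 | 2,4-bis(benzyloxy)-6-(tert-butyldimethylsilyloxy)benzaldehyde | O=Cc1c(O[Si](C)(C)C(C)(C)C)cc(OCc2ccccc2)cc1OCc1ccccc1 | intermediate
8 | 8-lithio-3-O-TBS-5,7,3',4'-tetra-O-benzylepicatechin | [Li]c1c(OCc4ccccc4)cc(OCc4ccccc4)c2c1O[C@H](c1ccc(OCc4ccccc4)c(OCc4ccccc4)c1)[C@H](O[Si](C)(C)C(C)(C)C)C2 | intermediate
9 | [2,4-bis(benzyloxy)-6-(TBSO)phenyl][(2R,3R)-5,7-bis(benzyloxy)-2-(3,4-bis(benzyloxy)phenyl)-3-(TBSO)chroman-8-yl]methanol, both carbinol epimers | OC(c1c(O[Si](C)(C)C(C)(C)C)cc(OCc4ccccc4)cc1OCc1ccccc1)c1c(OCc4ccccc4)cc(OCc4ccccc4)c2c1O[C@H](c1ccc(OCc4ccccc4)c(OCc4ccccc4)c1)[C@H](O[Si](C)(C)C(C)(C)C)C2 | intermediate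
10 | [2,4-bis(benzyloxy)-6-hydroxyphenyl][(2R,3R)-5,7-bis(benzyloxy)-2-(3,4-bis(benzyloxy)phenyl)-3-hydroxychroman-8-yl]methanol, both carbinol epimers | OC(c1c(O)cc(OCc4ccccc4)cc1OCc1ccccc1)c1c(OCc4ccccc4)cc(OCc4ccccc4)c2c1O[C@H](c1ccc(OCc4ccccc4)c(OCc4ccccc4)c1)[C@H](O)C2 | intermediate
11 | 3,4-bis(benzyloxy)benzaldehyde | O=Cc1ccc(OCc2ccccc2)c(OCc2ccccc2)c1 | starting material
12 | 4-ethynyl-1,2-bis(benzyloxy)benzene | C#Cc1ccc(OCc2ccccc2)c(OCc2ccccc2)c1 | intermediate
13 | 3,4,5-tris(benzyloxy)benzoic acid | OC(=O)c1cc(OCc2ccccc2)c(OCc2ccccc2)c(OCc2ccccc2)c1 | starting material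
14 | (Z)-2-[3,4-bis(benzyloxy)phenyl]ethenyl 3,4,5-tris(benzyloxy)benzoate | O=C(O/C=C\c1ccc(OCc2ccccc2)c(OCc2ccccc2)c1)c1cc(OCc2ccccc2)c(OCc2ccccc2)c(OCc2ccccc2)c1 | intermediate
15 | (Z)-o-quinone methide: 3,5-bis(benzyloxy)-6-[(flavan-8-yl)methylidene]cyclohexa-2,4-dienone, lower aryl syn to C=O, lower unit (2R,3R) with free 3-OH | O=C1C=C(OCc4ccccc4)C=C(OCc4ccccc4)/C1=C/c1c(OCc4ccccc4)cc(OCc4ccccc4)c2c1O[C@H](c1ccc(OCc4ccccc4)c(OCc4ccccc4)c1)[C@H](O)C2 | intermediate
16 | 5,7,3',4'-tetra-O-benzylepicatechin-3-O-(tri-O-benzylgallate)-(4β→8)-5,7,3',4'-tetra-O-benzylepicatechin, upper unit (2R,3R,4R), lower 3-OH free | O=C(O[C@@H]1[C@@H](c2c(OCc4ccccc4)cc(OCc4ccccc4)c3c2O[C@H](c2ccc(OCc4ccccc4)c(OCc4ccccc4)c2)[C@H](O)C3)c2c(OCc4ccccc4)cc(OCc4ccccc4)cc2O[C@@H]1c1ccc(OCc4ccccc4)c(OCc4ccccc4)c1)c1cc(OCc4ccccc4)c(OCc4ccccc4)c(OCc4ccccc4)c1 | intermediate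
17 | tetradeca-O-benzyl-3,3'-di-O-galloylprocyanidin B2 | O=C(O[C@@H]1[C@@H](c2c(OCc4ccccc4)cc(OCc4ccccc4)c3c2O[C@H](c2ccc(OCc4ccccc4)c(OCc4ccccc4)c2)[C@H](OC(=O)c2cc(OCc4ccccc4)c(OCc4ccccc4)c(OCc4ccccc4)c2)C3)c2c(OCc4ccccc4)cc(OCc4ccccc4)cc2O[C@@H]1c1ccc(OCc4ccccc4)c(OCc4ccccc4)c1)c1cc(OCc4ccccc4)c(OCc4ccccc4)c(OCc4ccccc4)c1 | intermediate
18 | 3,3'-di-O-galloylprocyanidin B2 | O=C(O[C@@H]1[C@@H](c2c(O)cc(O)c3c2O[C@H](c2ccc(O)c(O)c2)[C@H](OC(=O)c2cc(O)c(O)c(O)c2)C3)c2c(O)cc(O)cc2O[C@@H]1c1ccc(O)c(O)c1)c1cc(O)c(O)c(O)c1 | target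

**Step count**
Total steps: 12. Longest linear sequence: 8 steps (1, 2, 3, 6, 7, 10, 11, 12).

**Steps most likely to fail**

Step 10 (Proposed new method). What may go wrong:
- insufficient endo/exo or facial selectivity in the cycloaddition;
- loss of the (Z)-alkene geometry by C2–C3 rotation in a stepwise cationic pathway, giving the 2,3-trans series;
- competing Friedel–Crafts capture of the quinone methide instead of ring formation.

Fallback (known chemistry) sets out from 2 and returns at 17. Oxidation of 2 at C4 with DDQ in the presence of 2-ethoxyethanol (CH2Cl2, rt) gives 4β-(2-ethoxyethoxy)-5,7,3',4'-tetra-O-benzylepicatechin F1. Steglich esterification of F1 with 13 (DCC, DMAP) gives the electrophile, its 3-O-(tri-O-benzylgallate) F2. A second portion of 2 is esterified with 13 in the same way to the nucleophile 5,7,3',4'-tetra-O-benzylepicatechin 3-O-(tri-O-benzylgallate) F3. Condensation of F2 with excess F3 under catalytic TMSOTf in CH2Cl2 at −78 °C forms the C4–C8 bond trans to the 3-acyloxy group and gives 17 directly; step 12 follows.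

Step 6. What may go wrong:
- sluggish addition of the hindered, doubly ortho-substituted aryllithium to the hindered, electron-rich aldehyde;
- competing metalation of benzyl ethers or attack at silicon;
- ionisation of the resulting carbinol during handling (also relevant to step 7).

Fallback sets out from 6 and 2 and returns at 15. Reduction of 6 with NaBH4 (MeOH/THF, 0 °C) gives 3,5-bis(benzyloxy)-2-(hydroxymethyl)phenol F4. Mild acid-catalysed Friedel–Crafts benzylation of 2 with F4 (Sc(OTf)3 cat., CH2Cl2, low temperature, via the parent o-quinone methide) attaches the benzyl group at the nucleophilic C8 and gives the diarylmethane 8-[2,4-bis(benzyloxy)-6-hydroxybenzyl]-5,7,3',4'-tetra-O-benzylepicatechin F5. Oxidation of F5 at the doubly benzylic methylene with Ag2O, in the presence of 14 and the phosphoric acid, generates 15, which continues as in step 10. This avoids steps 2, 3, 5, 6 and 7.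

Step 9. What may go wrong:
- erosion of Z-selectivity or Markovnikov addition with this electron-rich aryl alkyne and bulky acid;
- isomerisation of the enol ester under the catalyst.

Fallback sets out from 12 and returns at 14. Rhodium-catalysed formal trans-hydroboration of 12 with pinacolborane ([Rh(cod)Cl]2, P(i-Pr)3, Et3N, cyclohexane, rt, via a vinylidene) gives the (Z)-alkenylboronate 2-[(Z)-2-(3,4-bis(benzyloxy)phenyl)ethenyl]-4,4,5,5-tetramethyl-1,3,2-dioxaborolane F6. Chan–Lam-type oxidative C–O coupling of F6 with 13 (Cu(OAc)2 cat., Et3N, 4 Å MS, O2, CH2Cl2, rt) proceeds with retention of alkene geometry and gives 14.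

**Further compounds**
F1 | step 10 | 4β-(2-ethoxyethoxy)-5,7,3',4'-tetra-O-benzylepicatechin | O[C@@H]1[C@@H](OCCOCC)c2c(OCc4ccccc4)cc(OCc4ccccc4)cc2O[C@@H]1c1ccc(OCc4ccccc4)c(OCc4ccccc4)c1
F2 | step 10 | 4β-(2-ethoxyethoxy)-5,7,3',4'-tetra-O-benzylepicatechin 3-O-(3,4,5-tri-O-benzylgallate) | O=C(O[C@@H]1[C@@H](OCCOCC)c2c(OCc4ccccc4)cc(OCc4ccccc4)cc2O[C@@H]1c1ccc(OCc4ccccc4)c(OCc4ccccc4)c1)c1cc(OCc4ccccc4)c(OCc4ccccc4)c(OCc4ccccc4)c1
F3 | step 10 | 5,7,3',4'-tetra-O-benzylepicatechin 3-O-(3,4,5-tri-O-benzylgallate) | c1c(OCc4ccccc4)cc(OCc4ccccc4)c2c1O[C@H](c1ccc(OCc4ccccc4)c(OCc4ccccc4)c1)[C@H](OC(=O)c1cc(OCc4ccccc4)c(OCc4ccccc4)c(OCc4ccccc4)c1)C2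
F4 | step 6 | 3,5-bis(benzyloxy)-2-(hydroxymethyl)phenol | OCc1c(O)cc(OCc2ccccc2)cc1OCc1ccccc1
F5 | step 6 | 8-[2,4-bis(benzyloxy)-6-hydroxybenzyl]-5,7,3',4'-tetra-O-benzylepicatechin | Oc1cc(OCc4ccccc4)cc(OCc4ccccc4)c1Cc1c(OCc4ccccc4)cc(OCc4ccccc4)c2c1O[C@H](c1ccc(OCc4ccccc4)c(OCc4ccccc4)c1)[C@H](O)C2
F6 | step 9 | 2-[(Z)-2-(3,4-bis(benzyloxy)phenyl)ethenyl]-4,4,5,5-tetramethyl-1,3,2-dioxaborolane | CC1(C)OB(/C=C\c2ccc(OCc3ccccc3)c(OCc3ccccc3)c2)OC1(C)C
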